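Take a small charge of starting material that decays by itself into side product while a gas, held over the liquid, seeps in and turns it into target. Ask how much of the charge the gas can save.

in all of them: starting material 2.0 mM; gas phase 0.12 mM (held); time 80 s
- south-east: protic impurity 0.480 mM
- north-west: protic impurity 0.400 mM

    2 dissolved gas → homo dimer (k1 = 670 L mol⁻¹ s⁻¹)
    gas phase ⇌ dissolved gas, rate k2*(csat - [dissolved gas]) (k2 = 0.13 s⁻¹, csat = 0.12 mM)
    starting material + dissolved gas → target (k3 = 1000 L mol⁻¹ s⁻¹)
    dissolved gas + target → over-reaction product (k4 = 58 L mol⁻¹ s⁻¹)
    dissolved gas + protic impurity → quenched reagent (k5 = 470 L mol⁻¹ s⁻¹)
    starting material → side product (k6 = 0.074 s⁻¹)

- for a step with 2 of a species take k times the square, and two of it per event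
- at the start none of the gas is dissolved
- run time (south-east): 80 s

1. which of these there is most of at the end, counted by the starting material in it, south-east (target / over-reaction product / starting material / side product)
2. which of these there is most of at the end, counted by the starting material in it, north-west (target / over-reaction product / starting material / side product)
3. the largest of these amounts at the end, in percent of the starting material charged, south-east
4. the largest of these amounts at the end, in percent of the starting material charged, north-west

Solve two extreme flasks first. In the first, let the liquid stand full of gas, at 0.12 mM, from the first moment. One number then splits the starting material: the even level 0.0740 mM, the dissolved gas at which its two routes run equally fast. Held at 0.12 mM, above that level, the gas sends 61.9% of the charge towards target.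

In the second, let gas enter at its fastest, 0.0156 mM s⁻¹, the rate into a liquid holding none, and let starting material catch every bit of it. Starting material then falls by its own decay plus this steady feed and reaches zero at 31.8 s, having caught 24.8% of the charge, target and over-reaction product together. That leaves 75.2% as the side floor: the part of the charge that decays even when all gas entering at full rate is caught.

The second extreme saves less of the charge than the first, and in a real flask gas enters below that feed once some has dissolved, so I expect the real flasks to end above the floor. At the start the protic impurity takes 10.1% of the gas in south-east and 8.59% in north-west. So I commit to side product on top in both flasks, and higher in south-east, where the share of the protic impurity is larger.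

The forecast gives side product at 83.4% in south-east and side product at 82.9% in north-west, holding that “the impurity level shifts this very little because it only slightly changes the dissolved gas level”. My floor lies under those figures and does not give them.

South-east ends with side product at 85.0% and north-west with side product at 84.6%, both above the side floor of 75.2%. At 40.0 s north-west holds dissolved gas at 0.0404 mM, under the even level, and by then 2.15% of its starting material is left. The neighbour of north-west, charged with 8.0 mM of starting material, has its side floor at 90.3% and reads 93.0% of side product.

The numbers were chosen freely, and the outcome is calculated.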